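**Plan**

- Retrosynthesis: remove the acetate and silyl groups. Cut the bond from the one-carbon bridge CH2 to the bridgehead CH next to the ketone (enolate alkylation). Then cut together the C(=O)–CH2 bond and the bond from the ring-fusion CH to the quaternary C–CH3 of the cyclohexanone, which excises CH2=CH and leaves a cyclobutanone. Then cut the side chain from the quaternary ring carbon, and take the cyclobutanone back to a cyclopropanol epoxide and an E-enone.
- Enabling feature: in the cyclohexanone ring D the run C(=O)–CH–CH(CH3)–C(CH3) is a latent cyclobutanone, and the remaining CH2–CH is a vinyl group on the neighbouring quaternary carbon. That carbon and the acetoxy carbon sit 1,4 and cis on the carbocyclic ring B, so a δ-lactone (carbonyl = future bridge CH2, ring O = future acetate O) can hold the two partners together.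
- Forward ring order: δ-lactone (temporary) → cyclobutanone → ring B and ring D closed in one operation → lactone opened by reduction → last bond closes the bicyclo[2.2.2]octanone.
- Stereochemistry: side-chain carbinol from (S)-linalool; CH–CH3 of ring B from methyl hydrogen (R)-3-methylglutarate; acetoxy carbon and quaternary C–CH3 from Shi epoxidation of an E-alkene plus stereospecific ring expansion; bridge CH–CH3 by cuprate addition anti to the bulky branch; quaternary side-chain carbon by alkylation anti to the neighbouring methyl; ring-fusion CH by the lactone bridge in the key step; bridgehead CH by geometry.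

Key step: step 17

Assumption: (S)-(+)-linalool is taken as purchasable in high enantiomeric purity; with enriched material only, the minor diastereomer formed at step 16 would be removed by chromatography.

**Route**

Step 1
Reactants: 1 (S)-(+)-linalool
Product: 2 (3S)-3-[(tert-butyldimethylsilyl)oxy]-3,7-dimethylocta-1,6-diene
Conditions: TBSOTf, 2,6-lutidine, CH2Cl2, 0 °C to rt
Reagents that add atoms: tert-butyldimethylsilyl trifluoromethanesulfonate, CC(C)(C)[Si](C)(C)OS(=O)(=O)C(F)(F)F
Why: silyl triflate silylation of a hindered tertiary alcohol; the carbinol centre is not touched.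

Step 2
Reactants: 2 (3S)-3-[(tert-butyldimethylsilyl)oxy]-3,7-dimethylocta-1,6-diene
Product: 3 (4S)-4-[(tert-butyldimethylsilyl)oxy]-4-methylhex-5-enal
Conditions: O3 (1.0 equiv), CH2Cl2, −78 °C, Sudan Red 7B end point; then PPh3, −78 °C to rt
Reagents that add atoms: ozone, [O-][O+]=O
Why: chemoselective ozonolysis; the electron-rich trisubstituted alkene should be cleaved well before the vinyl group, which is slowed by the neighbouring quaternary silyloxy carbon.

Step 3
Reactants: 3 (4S)-4-[(tert-butyldimethylsilyl)oxy]-4-methylhex-5-enal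
Product: 4 (4S)-4-[(tert-butyldimethylsilyl)oxy]-4-methylhex-5-enoic acid
Conditions: NaClO2, NaH2PO4, 2-methyl-2-butene, tBuOH/H2O, 0 °C to rt
Reagents that add atoms: sodium chlorite, [Na+].[O-]Cl=O
Why: Pinnick oxidation; the alkene scavenger protects the vinyl group from hypochlorite.

Step 4
Reactants: 4 (4S)-4-[(tert-butyldimethylsilyl)oxy]-4-methylhex-5-enoic acid
Product: 6 tert-butyl{[(3S)-5-iodo-3-methylpent-1-en-3-yl]oxy}dimethylsilane, via Barton ester 5 (not isolated)
Conditions: N-hydroxypyridine-2-thione, DCC, DMAP (cat.), CH2Cl2, 0 °C, dark; then CHI3, hν (tungsten lamp), rt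
Reagents that add atoms: iodoform, IC(I)I
Why: Barton decarboxylative iodination (radical chain); the primary radical should take iodine from CHI3 much faster than it can add to the remote vinyl group, and the carbinol centre is untouched.

Step 5
Reactants: 7 methyl hydrogen (R)-3-methylglutarate
Product: 8 methyl (3R)-5-hydroxy-3-methylpentanoate
Conditions: BH3·SMe2, THF, 0 °C to rt; MeOH quench
Reagents that add atoms: none
Why: chemoselective borane reduction of the carboxylic acid beside the methyl ester.

Step 6
Reactants: 8 methyl (3R)-5-hydroxy-3-methylpentanoate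
Product: 9 methyl (3R)-3-methyl-5-oxopentanoate
Conditions: TEMPO (cat.), PhI(OAc)2, CH2Cl2, rt
Reagents that add atoms: none
Why: oxoammonium oxidation of a primary alcohol to the aldehyde; the stereocentre is β to the new carbonyl and cannot epimerise.

Step 7
Reactants: 9 methyl (3R)-3-methyl-5-oxopentanoate; 10 3-(triphenyl-λ5-phosphanylidene)butan-2-one
Product: 11 methyl (3R,5E)-3,6-dimethyl-7-oxooct-5-enoate
Conditions: toluene, 90 °C
Reagents that add atoms: none
Why: Wittig reaction of a stabilised ylide, which should give the E-trisubstituted enone that the later stereospecific steps require.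

Step 8
Reactants: 11 methyl (3R,5E)-3,6-dimethyl-7-oxooct-5-enoate
Product: 12 methyl (3R,5E)-3,6-dimethyl-7-[(triethylsilyl)oxy]octa-5,7-dienoate
Conditions: TESOTf, Et3N, CH2Cl2, 0 °C
Reagents that add atoms: triethylsilyl trifluoromethanesulfonate, CC[Si](CC)(CC)OS(=O)(=O)C(F)(F)F
Why: soft enolisation of the methyl ketone to the cross-conjugated 2-silyloxy diene; the ester is not enolised under these conditions.

Step 9
Reactants: 12 methyl (3R,5E)-3,6-dimethyl-7-[(triethylsilyl)oxy]octa-5,7-dienoate
Product: 13 methyl (3R,5E)-3-methyl-6-{1-[(triethylsilyl)oxy]cyclopropyl}hept-5-enoate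
Conditions: Et2Zn, CH2I2, CH2Cl2, 0 °C
Reagents that add atoms: diiodomethane, ICI
Why: Simmons–Smith (Furukawa) cyclopropanation, selective for the electron-rich silyl enol ether double bond of a 2-silyloxy diene.

Step 10
Reactants: 13 methyl (3R,5E)-3-methyl-6-{1-[(triethylsilyl)oxy]cyclopropyl}hept-5-enoate
Product: 14 methyl (3R)-3-methyl-4-[(2R,3S)-3-methyl-3-{1-[(triethylsilyl)oxy]cyclopropyl}oxiran-2-yl]butanoate
Conditions: D-fructose-derived Shi ketone (30 mol %), Oxone (2KHSO5·KHSO4·K2SO4), K2CO3, Bu4NHSO4 (cat.), MeCN/CH2(OMe)2/aqueous buffer (pH 10.5), 0 °C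
Reagents that add atoms: potassium peroxymonosulfate (active part of Oxone), [K+].[O-]S(=O)(=O)OO
Why: Shi asymmetric epoxidation of an E-trisubstituted alkene through the spiro transition state; the D-fructose ketone should deliver oxygen in the same facial sense as for trans-β-methylstyrene, which sets both oxirane carbons under catalyst control.

Step 11
Reactants: 14 methyl (3R)-3-methyl-4-[(2R,3S)-3-methyl-3-{1-[(triethylsilyl)oxy]cyclopropyl}oxiran-2-yl]butanoate
Product: 17 (4R,6R)-4-methyl-6-[(1R)-1-methyl-2-oxocyclobutyl]oxan-2-one, via cyclopropanol epoxide 15 (not isolated), via hydroxy ester 16 (not isolated)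
Conditions: Bu4NF, AcOH, THF, 0 °C; then PPTS (cat.), benzene, 60 °C
Reagents that add atoms: none
Why: semipinacol ring expansion of a cyclopropanol epoxide to a β-hydroxy cyclobutanone, in which a cyclopropane bond migrates anti to the breaking C–O bond (inversion at the quaternary carbon, retention at the carbinol carbon), followed by acid-catalysed lactonisation to the cis-4,6-disubstituted δ-lactone.

Step 12
Reactants: 17 (4R,6R)-4-methyl-6-[(1R)-1-methyl-2-oxocyclobutyl]oxan-2-one
Product: 18 (4R,6R)-4-methyl-6-[(1R)-1-methyl-4-oxocyclobut-2-en-1-yl]oxan-2-one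
Conditions: LiN(iPr)2, THF, −78 °C; then N-tert-butylbenzenesulfinimidoyl chloride, −78 °C
Reagents that add atoms: none
Why: Proposed new method: the ketone enolate (only the CH2 side can enolise, and the ketone is more acidic than the lactone) is sulfenylated at carbon and the adduct should collapse by intramolecular syn-elimination through a five-membered transition state, for which the cis C–H of a cyclobutane is almost eclipsed, at a temperature where the 4,4-disubstituted cyclobutenone does not ring-open; the closest known reaction type is the Mukaiyama one-pot dehydrogenation of five- to seven-membered ketone enolates with this reagent, and selenoxide syn-elimination.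

Step 13
Reactants: 18 (4R,6R)-4-methyl-6-[(1R)-1-methyl-4-oxocyclobut-2-en-1-yl]oxan-2-one
Product: 19 (4R,6R)-6-{(1R,4R)-1,4-dimethyl-2-[(triethylsilyl)oxy]cyclobut-2-en-1-yl}-4-methyloxan-2-one
Conditions: Me2CuLi (from MeLi and CuI), Et3SiCl, THF, −78 °C
Reagents that add atoms: lithium dimethylcuprate, [Li+].C[Cu-]C; chlorotriethylsilane, CC[Si](Cl)(CC)CC
Why: cuprate conjugate addition to a cyclobutenone, in which methyl should enter anti to the lactone-bearing branch on the adjacent quaternary carbon and hence cis to its methyl; the enolate is trapped as a silyl enol ether that masks the cyclobutanone through steps 14 to 16.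

Step 14
Reactants: 19 (4R,6R)-6-{(1R,4R)-1,4-dimethyl-2-[(triethylsilyl)oxy]cyclobut-2-en-1-yl}-4-methyloxan-2-one
Product: 20 (4R,6R)-6-{(1R,4R)-1,4-dimethyl-2-[(triethylsilyl)oxy]cyclobut-2-en-1-yl}-3-(1-hydroxyethyl)-4-methyloxan-2-one (mixture at C3 and the carbinol carbon)
Conditions: LiN(iPr)2, THF, −78 °C; then CH3CHO; H2O quench
Reagents that add atoms: acetaldehyde, CC=O
Why: aldol addition of the lactone lithium enolate; both new centres are erased in steps 15 and 16, so their configuration does not matter.

Step 15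
Reactants: 20 aldol adduct
Product: 22 (3E,4R,6R)-6-{(1R,4R)-1,4-dimethyl-2-[(triethylsilyl)oxy]cyclobut-2-en-1-yl}-3-ethylidene-4-methyloxan-2-one, via mesylate 21 (not isolated)
Conditions: MsCl, Et3N, CH2Cl2, 0 °C; then DBU, rt
Reagents that add atoms: none
Why: mesylation and E1cB elimination to the α-ethylidene lactone; either alkene isomer serves in the next step.

Step 16
Reactants: 22 α-ethylidene lactone; 6 tert-butyl{[(3S)-5-iodo-3-methylpent-1-en-3-yl]oxy}dimethylsilane
Product: 24 (3R,4R,6R)-3-{(3S)-3-[(tert-butyldimethylsilyl)oxy]-3-methylpent-4-en-1-yl}-6-[(1R,2R)-1,2-dimethyl-4-oxocyclobutyl]-3-ethenyl-4-methyloxan-2-one, via silyl enol ether 23 (not isolated)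
Conditions: LiN(iPr)2, DMPU, THF, −78 °C; then 6, −78 to −20 °C; then 1 M HCl, THF, 0 °C
Reagents that add atoms: none
Why: deconjugative alkylation: γ-deprotonation gives the extended dienolate, which alkylates at the α-carbon, and the iodide should approach anti to the neighbouring ring methyl, so that the vinyl group ends cis and the side chain trans to it; the acid work-up then frees the cyclobutanone.

Step 17
Reactants: 24 vinyl lactone carrying the cyclobutanone
Product: 25 1-{(3S)-3-[(tert-butyldimethylsilyl)oxy]-3-methylpent-4-en-1-yl}-6,7,11-trimethyl-9-oxatricyclo[6.2.2.0(2,7)]dodecane-4,10-dione (cis-fused; all centres as in the target)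
Conditions: [Rh(C2H4)2Cl]2 (5 mol %), P[3,5-(CF3)2C6H3]3 (24 mol %), 1,4-dioxane, 110 °C, sealed tube
Reagents that add atoms: none
Why: Monovalent rhodium inserts into the strained C(=O)–C(quaternary) bond of the cyclobutanone to give a five-membered acyl alkyl metallacycle of trivalent rhodium, the tethered vinyl group undergoes migratory insertion, and C(sp3)–C(sp3) reductive elimination follows, so that CH2=CH is stitched in between the carbonyl carbon and the quaternary carbon with retention at the latter. The closest known reaction type is the rhodium-catalysed intramolecular cut-and-sew carboacylation of cyclobutanones that carry an olefin tethered at C2, which gives fused cyclohexanones with a quaternary ring-fusion carbon. Ring D arises by two-carbon expansion of the four-membered ring (formal 4+2), and ring B by 6-exo-type bonding of the internal vinyl carbon to the quaternary carbon, bridged across the boat form of the δ-lactone. The one new stereocentre, the ring-fusion CH, is set by the lactone bridge: in the 2-oxabicyclo[2.2.2]octanone that forms, the torsion about the new bond is held near 0°, so only the cis-fused cyclohexanone can close, on the lactone side and away from the ring-B methyl. The step needs cleavage of the more substituted acyl–carbon bond, insertion faster than loss of CO, and the right one of two vinyl groups; insertion on the CH2 side is reversible and has no olefin within reach, the electron-poor phosphine favours insertion over decarbonylation, and the side-chain vinyl group is too remote to reach the metal.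

Step 18
Reactants: 25 tricyclic keto lactone
Product: 28 5-hydroxy-8-(hydroxymethyl)-4,4a,7-trimethyl-8-{(3S)-3-[(tert-butyldimethylsilyl)oxy]-3-methylpent-4-en-1-yl}octahydronaphthalen-2(1H)-one (cis-fused; all centres as in the target), via silyl enol ether 26 (not isolated), via silylated diol 27 (not isolated)
Conditions: LiN(iPr)2, Me3SiCl, THF, −78 °C; then LiAlH4, −78 to 0 °C; then 1 M HCl, 0 °C
Reagents that add atoms: none
Why: the ketone is masked in the flask as its silyl enol ether (the lactone has no α-hydrogen), LiAlH4 reduces the lactone to the diol, and the acid work-up returns the ketone.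

Step 19
Reactants: 28 keto diol
Product: 29 primary p-toluenesulfonate of 28
Conditions: TsCl, pyridine, DMAP (cat.), CH2Cl2, 0 °C to rt
Reagents that add atoms: p-toluenesulfonyl chloride, Cc1ccc(cc1)S(Cl)(=O)=O
Why: selective sulfonylation of the primary alcohol over the hindered secondary one next to a quaternary carbon.

Step 20
Reactants: 29 keto tosylate
Product: 30 triethylsilyl ether of 29 at the secondary hydroxyl
Conditions: TESOTf, 2,6-lutidine, CH2Cl2, −78 °C
Reagents that add atoms: triethylsilyl trifluoromethanesulfonate, CC[Si](CC)(CC)OS(=O)(=O)C(F)(F)F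
Why: silylation blocks the alkoxide, which would otherwise displace the tosylate in the next step to give a bridged ether.

Step 21
Reactants: 30 silylated keto tosylate
Product: 31 tricyclic ketone with the target skeleton, secondary OSiEt3 and tertiary OSi(tBu)Me2
Conditions: KOtBu, tBuOH/THF, rt to 50 °C
Reagents that add atoms: none
Why: intramolecular enolate C-alkylation under equilibrating conditions; only the enolate toward the CH2 next to the CH–CH3 can reach the tosylate (the other would have to close a four-membered ring), and the bridgehead configuration is fixed by the geometry of the bicyclo[2.2.2]octanone.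

Step 22
Reactants: 31 bis-silyl tricyclic ketone
Product: 32 tricyclic keto diol (the target without its acetyl group)
Conditions: Bu4NF, THF, 50 °C
Reagents that add atoms: none
Why: fluoride cleavage of both silyl ethers under conditions that do not ionise the tertiary allylic alcohol.

Step 23
Reactants: 32 tricyclic keto diol
Product: 33 target CNP0281208.1
Conditions: Ac2O, pyridine, DMAP (cat.), CH2Cl2, 0 °C
Reagents that add atoms: acetic anhydride, CC(=O)OC(C)=O
Why: acetylation of the secondary alcohol, which should be much faster than that of the tertiary allylic alcohol.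

**Compound list**

1 | (S)-(+)-linalool | C=C[C@@](C)(O)CCC=C(C)C | starting material
2 | (3S)-3-[(tert-butyldimethylsilyl)oxy]-3,7-dimethylocta-1,6-diene | C=C[C@@](C)(O[Si](C)(C)C(C)(C)C)CCC=C(C)C | intermediate
3 | (4S)-4-[(tert-butyldimethylsilyl)oxy]-4-methylhex-5-enal | C=C[C@@](C)(O[Si](C)(C)C(C)(C)C)CCC=O | intermediate
4 | (4S)-4-[(tert-butyldimethylsilyl)oxy]-4-methylhex-5-enoic acid | C=C[C@@](C)(O[Si](C)(C)C(C)(C)C)CCC(=O)O | intermediate
5 | Barton ester of 4 (2-thioxopyridin-1(2H)-yl ester; formed in the flask) | C=C[C@@](C)(O[Si](C)(C)C(C)(C)C)CCC(=O)On1ccccc1=S | intermediate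
6 | tert-butyl{[(3S)-5-iodo-3-methylpent-1-en-3-yl]oxy}dimethylsilane | C=C[C@@](C)(O[Si](C)(C)C(C)(C)C)CCI | intermediate
7 | methyl hydrogen (R)-3-methylglutarate | COC(=O)C[C@H](C)CC(=O)O | starting material
8 | methyl (3R)-5-hydroxy-3-methylpentanoate | COC(=O)C[C@H](C)CCO | intermediate
9 | methyl (3R)-3-methyl-5-oxopentanoate | COC(=O)C[C@H](C)CC=O | intermediate
10 | 3-(triphenyl-λ5-phosphanylidene)butan-2-one | CC(=O)C(C)=P(c1ccccc1)(c1ccccc1)c1ccccc1 | starting material
11 | methyl (3R,5E)-3,6-dimethyl-7-oxooct-5-enoate | COC(=O)C[C@H](C)C/C=C(\C)C(C)=O | intermediate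
12 | methyl (3R,5E)-3,6-dimethyl-7-[(triethylsilyl)oxy]octa-5,7-dienoate | COC(=O)C[C@H](C)C/C=C(\C)C(=C)O[Si](CC)(CC)CC | intermediate
13 | methyl (3R,5E)-3-methyl-6-{1-[(triethylsilyl)oxy]cyclopropyl}hept-5-enoate | COC(=O)C[C@H](C)C/C=C(\C)C1(CC1)O[Si](CC)(CC)CC | intermediate
14 | methyl (3R)-3-methyl-4-[(2R,3S)-3-methyl-3-{1-[(triethylsilyl)oxy]cyclopropyl}oxiran-2-yl]butanoate | COC(=O)C[C@H](C)C[C@H]1O[C@]1(C)C2(CC2)O[Si](CC)(CC)CC | intermediate
15 | methyl (3R)-4-[(2R,3S)-3-(1-hydroxycyclopropyl)-3-methyloxiran-2-yl]-3-methylbutanoate (formed in the flask) | COC(=O)C[C@H](C)C[C@H]1O[C@]1(C)C2(O)CC2 | intermediate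
16 | methyl (3R,5R)-5-hydroxy-3-methyl-5-[(1R)-1-methyl-2-oxocyclobutyl]pentanoate (formed in the flask) | COC(=O)C[C@H](C)C[C@@H](O)[C@@]1(C)CCC1=O | intermediate
17 | (4R,6R)-4-methyl-6-[(1R)-1-methyl-2-oxocyclobutyl]oxan-2-one | O=C1C[C@H](C)C[C@@H](O1)[C@@]2(C)CCC2=O | intermediate
18 | (4R,6R)-4-methyl-6-[(1R)-1-methyl-4-oxocyclobut-2-en-1-yl]oxan-2-one | O=C1C[C@H](C)C[C@@H](O1)[C@@]2(C)C=CC2=O | intermediate
19 | (4R,6R)-6-{(1R,4R)-1,4-dimethyl-2-[(triethylsilyl)oxy]cyclobut-2-en-1-yl}-4-methyloxan-2-one | O=C1C[C@H](C)C[C@@H](O1)[C@@]2(C)[C@H](C)C=C2O[Si](CC)(CC)CC | intermediate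
20 | 3-(1-hydroxyethyl) derivative of 19 (mixture at C3 and the carbinol carbon) | O=C1C(C(C)O)[C@H](C)C[C@@H](O1)[C@@]2(C)[C@H](C)C=C2O[Si](CC)(CC)CC | intermediate
21 | methanesulfonate of 20 (formed in the flask) | O=C1C(C(C)OS(C)(=O)=O)[C@H](C)C[C@@H](O1)[C@@]2(C)[C@H](C)C=C2O[Si](CC)(CC)CC | intermediate
22 | (3E,4R,6R)-6-{(1R,4R)-1,4-dimethyl-2-[(triethylsilyl)oxy]cyclobut-2-en-1-yl}-3-ethylidene-4-methyloxan-2-one | O=C1/C(=C/C)[C@H](C)C[C@@H](O1)[C@@]2(C)[C@H](C)C=C2O[Si](CC)(CC)CC | intermediate
23 | silyl enol ether of 24 (alkylation product before acid work-up) | O=C1[C@@](C=C)(CC[C@](C)(O[Si](C)(C)C(C)(C)C)C=C)[C@H](C)C[C@@H](O1)[C@@]2(C)[C@H](C)C=C2O[Si](CC)(CC)CC | intermediate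
24 | (3R,4R,6R)-3-{(3S)-3-[(tert-butyldimethylsilyl)oxy]-3-methylpent-4-en-1-yl}-6-[(1R,2R)-1,2-dimethyl-4-oxocyclobutyl]-3-ethenyl-4-methyloxan-2-one | O=C1[C@@](C=C)(CC[C@](C)(O[Si](C)(C)C(C)(C)C)C=C)[C@H](C)C[C@@H](O1)[C@@]2(C)[C@H](C)CC2=O | intermediate
25 | 1-{(3S)-3-[(tert-butyldimethylsilyl)oxy]-3-methylpent-4-en-1-yl}-6,7,11-trimethyl-9-oxatricyclo[6.2.2.0(2,7)]dodecane-4,10-dione, cis-fused | O=C1O[C@@H]2C[C@@H](C)[C@@]1(CC[C@](C)(O[Si](C)(C)C(C)(C)C)C=C)[C@@H]1CC(=O)C[C@@H](C)[C@]21C | intermediate
26 | trimethylsilyl enol ether of 25 (formed in the flask; one regioisomer drawn, the other serves equally) | O=C1O[C@@H]2C[C@@H](C)[C@@]1(CC[C@](C)(O[Si](C)(C)C(C)(C)C)C=C)[C@@H]1C=C(O[Si](C)(C)C)C[C@@H](C)[C@]21C | intermediate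
27 | diol from reduction of 26, enol ether still in place (formed in the flask) | OC[C@@]1(CC[C@](C)(O[Si](C)(C)C(C)(C)C)C=C)[C@H](C)C[C@@H](O)[C@@]2(C)[C@H](C)CC(O[Si](C)(C)C)=C[C@@H]12 | intermediate
28 | 5-hydroxy-8-(hydroxymethyl)-4,4a,7-trimethyl-8-{(3S)-3-[(tert-butyldimethylsilyl)oxy]-3-methylpent-4-en-1-yl}octahydronaphthalen-2(1H)-one, cis-fused | OC[C@@]1(CC[C@](C)(O[Si](C)(C)C(C)(C)C)C=C)[C@H](C)C[C@@H](O)[C@@]2(C)[C@H](C)CC(=O)C[C@@H]12 | intermediate
29 | primary p-toluenesulfonate of 28 | Cc1ccc(cc1)S(=O)(=O)OC[C@@]1(CC[C@](C)(O[Si](C)(C)C(C)(C)C)C=C)[C@H](C)C[C@@H](O)[C@@]2(C)[C@H](C)CC(=O)C[C@@H]12 | intermediate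
30 | triethylsilyl ether of 29 at the secondary hydroxyl | Cc1ccc(cc1)S(=O)(=O)OC[C@@]1(CC[C@](C)(O[Si](C)(C)C(C)(C)C)C=C)[C@H](C)C[C@@H](O[Si](CC)(CC)CC)[C@@]2(C)[C@H](C)CC(=O)C[C@@H]12 | intermediate
31 | target skeleton with secondary OSiEt3 and tertiary OSi(tBu)Me2 | C=C[C@@](C)(O[Si](C)(C)C(C)(C)C)CC[C@@]12C[C@H]3C(=O)C[C@@H]1[C@](C)([C@@H]3C)[C@H](O[Si](CC)(CC)CC)C[C@H]2C | intermediate
32 | tricyclic keto diol (target without the acetyl group) | C=C[C@@](C)(O)CC[C@@]12C[C@H]3C(=O)C[C@@H]1[C@](C)([C@@H]3C)[C@H](O)C[C@H]2C | intermediate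
33 | CNP0281208.1 | C=C[C@@](C)(O)CC[C@@]12C[C@H]3C(=O)C[C@@H]1[C@](C)([C@@H]3C)[C@H](OC(C)=O)C[C@H]2C | target

**Step count and risks**

Total step count: 23. Steps 1 to 4 make the side-chain iodide 6; steps 5 to 23 are the main line.
Longest linear sequence: 19 steps (7 to 33).

Step 12 (the labelled step). The enolate may be sulfenylated but fail to eliminate, or the strained enone may be consumed as it forms by conjugate addition of diisopropylamine or of unreacted enolate. The fallback uses known reactions, sets out from diene 12 and returns at 19. Cyclopropanation of 12 with the methyl-substituted carbenoid from Et2Zn and 1,1-diiodoethane gives the methylcyclopropyl silyl ether F1 as a mixture at the two new ring carbons. Shi epoxidation as in step 10 gives the epoxide F2. Desilylation, ring expansion (the more substituted cyclopropane carbon migrates, with retention) and lactonisation as in step 11 give the 3-methylcyclobutanone lactone F3, and its epimer at the new CH–CH3 carbon is removed by chromatography. Enolisation on the only open side (LiN(iPr)2, Et3SiCl) then gives 19. The price is the loss of control at that one centre.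

Step 17. Loss of CO from the acyl rhodium intermediate (ring contraction to a cyclopropane) or plain non-insertion may win if the boat lactone cannot bring the hindered vinyl group to the metal; slow bond formation next to two quaternary carbons is the weak point.

Step 21. Substitution at the neopentyl-type CH2 is slow, so O-alkylation of the enolate to a bridged enol ether, or decay of the tosylate, may overtake C-alkylation. The fallback sets out from 28 and returns at 31. Both hydroxyls are silylated with TESOTf to give the bis(triethylsilyl) ether F4. Swern conditions oxidise the primary triethylsilyl ether directly to the non-enolisable keto aldehyde F5. Catalytic KOtBu closes the bicyclo[2.2.2]octanone by intramolecular aldol addition to the β-hydroxy ketone F6, which cannot dehydrate at the bridgehead. Thiocarbonyldiimidazole gives the imidazolyl thiocarbonate F7, and Bu3SnH with AIBN (Barton–McCombie deoxygenation) gives 31.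

Further compounds

F1 | step 12 | methyl (3R,5E)-3-methyl-6-{2-methyl-1-[(triethylsilyl)oxy]cyclopropyl}hept-5-enoate (mixture at the cyclopropane carbons) | COC(=O)C[C@H](C)C/C=C(\C)C1(CC1C)O[Si](CC)(CC)CC
F2 | step 12 | methyl (3R)-3-methyl-4-[(2R,3S)-3-methyl-3-{2-methyl-1-[(triethylsilyl)oxy]cyclopropyl}oxiran-2-yl]butanoate | COC(=O)C[C@H](C)C[C@H]1O[C@]1(C)C2(CC2C)O[Si](CC)(CC)CC
F3 | step 12 | (4R,6R)-6-[(1R,2R)-1,2-dimethyl-4-oxocyclobutyl]-4-methyloxan-2-one | O=C1C[C@H](C)C[C@@H](O1)[C@@]2(C)[C@H](C)CC2=O
F4 | step 21 | bis(triethylsilyl) ether of 28 | CC[Si](CC)(CC)OC[C@@]1(CC[C@](C)(O[Si](C)(C)C(C)(C)C)C=C)[C@H](C)C[C@@H](O[Si](CC)(CC)CC)[C@@]2(C)[C@H](C)CC(=O)C[C@@H]12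
F5 | step 21 | keto aldehyde from F4 | O=C[C@@]1(CC[C@](C)(O[Si](C)(C)C(C)(C)C)C=C)[C@H](C)C[C@@H](O[Si](CC)(CC)CC)[C@@]2(C)[C@H](C)CC(=O)C[C@@H]12
F6 | step 21 | bridge-hydroxylated analogue of 31 (aldol product, either epimer at the carbinol) | C=C[C@@](C)(O[Si](C)(C)C(C)(C)C)CC[C@@]12C(O)[C@H]3C(=O)C[C@@H]1[C@](C)([C@@H]3C)[C@H](O[Si](CC)(CC)CC)C[C@H]2C
F7 | step 21 | O-(imidazol-1-ylthiocarbonyl) derivative of F6 | C=C[C@@](C)(O[Si](C)(C)C(C)(C)C)CC[C@@]12C(OC(=S)n3ccnc3)[C@H]4C(=O)C[C@@H]1[C@](C)([C@@H]4C)[C@H](O[Si](CC)(CC)CC)C[C@H]2C
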